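**Plan**

- Cuts, in lignan numbering (C7/C8/C9 on the guaiacyl side of the furofuran, C7'/C8'/C9' on the dihydrobenzofuranyl side): C9'H2 back to a lactone carbonyl, then C8'–C7' (furofuran ring B), then the C9–O–C7' benzyl ether, then C7–C8 (aldol); in the dihydrobenzofuran, the C2–C3 bond.
- Enabling feature: C7'–H is benzylic and α to the ring-B oxygen and lies 1,5 to C8'. C8' is the α-carbon of the γ-lactone O–C7–C8–C8'–C9'(=O) (ring A at the lactone level) and can be turned into a diazo carbon.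
- Forward order: the dihydrobenzofuran ring is closed first (fragment B, a benzylic bromide). The acyclic aldol diol (fragment A) is etherified with it, ring A is formed as the lactone, C8' is diazotised, ring B is closed by C–H insertion, and the lactone is reduced to the ether before desilylation.
- Stereochemistry: C7 and C8 come from an auxiliary-controlled anti-aldol. C8' follows from the obligatory cis ring fusion and C7' from the kinetic endo preference of the insertion. C2/C3 of the dihydrobenzofuran (cis) come from a C–H insertion catalysed by a chiral dirhodium carboxylate.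

Key step: step 18

Remark: the descriptors of the target are read literally, which means a 2,3-cis dihydrobenzofuran (2S,3S) and an endo,endo furofuran (7S,8S,7'S,8'S).
Assumption: Rh2(R-PTTL)4 is taken to select the carbenoid face that leads to the (2S,3R) cis ester of step 9; should it favour the mirror image, Rh2(S-PTTL)4 is used with nothing else changed.
Abbreviations: TBS = tert-butyldimethylsilyl; TIPS = triisopropylsilyl; Ar = 4-(TBS-oxy)-3-methoxyphenyl; DHB = (2S,3S)-7-methoxy-2-Ar-3-[(TIPS-oxy)methyl]-2,3-dihydro-1-benzofuran-5-yl (2-Ar and 3-CH2O cis).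

**Fragment A: the aldol diol**

Step 1
Reactants: 1 pent-4-enoic acid; 2 (S)-4-benzyl-1,3-oxazolidin-2-one
Product: 3 (S)-4-benzyl-3-(pent-4-enoyl)-1,3-oxazolidin-2-one
Conditions: t-BuCOCl, Et3N, THF, −20 °C; then LiCl, 2, −20 °C → rt
Reagents that add atoms: none
Why: N-acylation of the LiCl-activated oxazolidinone by the mixed pivalic anhydride of 1 (standard loading of an Evans auxiliary), which reacts at the less hindered pentenoyl carbonyl and creates no stereocentre.

Step 2
Reactants: 4 vanillin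
Product: 5 4-(tert-butyldimethylsilyloxy)-3-methoxybenzaldehyde
Conditions: TBSCl, imidazole, DMF, rt
Reagents that add atoms: tert-butyldimethylsilyl chloride, CC(C)(C)[Si](C)(C)Cl
Why: Imidazole-promoted silylation of the phenol, which masks the acidic OH for the enolate, organolithium and carbenoid steps and is removed only by fluoride at the end.

Step 3
Reactants: 3 (S)-4-benzyl-3-(pent-4-enoyl)-1,3-oxazolidin-2-one; 5 4-(tert-butyldimethylsilyloxy)-3-methoxybenzaldehyde
Product: 7 (4S)-4-benzyl-3-[(2R,3S)-3-Ar-3-hydroxy-2-(prop-2-en-1-yl)propanoyl]-1,3-oxazolidin-2-one, via O-trimethylsilyl aldol adduct 6 (not isolated)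
Conditions: MgCl2 (20 mol%), Et3N, Me3SiCl, EtOAc, rt; then MeOH, CF3CO2H (cat.), 0 °C
Reagents that add atoms: none
Why: Magnesium-halide-catalysed anti-selective Evans aldol, in which the chelated Z-magnesium enolate of 3 adds to the non-enolisable aldehyde on the face away from the benzyl group through a boat-like transition state while Me3SiCl silylates the aldolate and turns over MgCl2, so that C8 (2R) and C7 (3S) are set anti; brief acidic methanolysis then removes the labile trimethylsilyl group.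

Step 4
Reactants: 7 (4S)-4-benzyl-3-[(2R,3S)-3-Ar-3-hydroxy-2-(prop-2-en-1-yl)propanoyl]-1,3-oxazolidin-2-one
Product: 8 (1S,2S)-1-Ar-2-(prop-2-en-1-yl)propane-1,3-diol
Conditions: LiBH4, MeOH (1 equiv), THF, 0 °C
Reagents that add atoms: none
Why: Reductive cleavage of the N-acyl oxazolidinone by LiBH4 at the exocyclic imide carbonyl, which should give the primary alcohol C9 without touching the two stereocentres and return the auxiliary.

**Fragment B: the cis-dihydrobenzofuran bromide**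

Step 5
Reactants: 9 4-bromo-2-methoxyphenol
Product: 10 4-bromo-2-iodo-6-methoxyphenol
Conditions: N-iodosuccinimide, TsOH·H2O (10 mol%), MeCN, 0 °C → rt
Reagents that add atoms: N-iodosuccinimide, O=C1CCC(=O)N1I
Why: Phenol-directed electrophilic aromatic iodination, in which the para position is blocked by bromine and one ortho position by methoxy, so iodine can enter only at C6.

Step 6
Reactants: 5 4-(tert-butyldimethylsilyloxy)-3-methoxybenzaldehyde
Product: 11 [4-(tert-butyldimethylsilyloxy)-3-methoxyphenyl]methanol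
Conditions: NaBH4, MeOH, 0 °C
Reagents that add atoms: none
Why: Borohydride reduction of the aryl aldehyde to the benzylic alcohol, under which the aryl silyl ether is inert at 0 °C.

Step 7
Reactants: 10 4-bromo-2-iodo-6-methoxyphenol; 11 [4-(tert-butyldimethylsilyloxy)-3-methoxyphenyl]methanol
Product: 12 5-bromo-1-iodo-3-methoxy-2-[(Ar-methyl)oxy]benzene
Conditions: PPh3, DIAD, THF, 0 °C → rt
Reagents that add atoms: none
Why: Mitsunobu etherification, in which the acidic 2,6-disubstituted phenol is alkylated by the primary benzylic oxyphosphonium ion under neutral conditions that spare the base-labile aryl silyl ether.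

Step 8
Reactants: 12 5-bromo-1-iodo-3-methoxy-2-[(Ar-methyl)oxy]benzene
Product: 13 ethyl 2-{5-bromo-3-methoxy-2-[(Ar-methyl)oxy]phenyl}-2-diazoacetate
Conditions: ethyl diazoacetate, Pd(PPh3)4 (5 mol%), Ag2CO3 (0.5 equiv), Et3N, toluene, rt
Reagents that add atoms: ethyl diazoacetate, CCOC(=O)C=[N+]=[N-]
Why: Palladium-catalysed cross-coupling of an aryl iodide with a diazoacetate with retention of the diazo group (oxidative addition of zerovalent palladium to C–I, far faster than to C–Br at room temperature, silver-assisted transfer of the diazo carbon, reductive elimination), which installs the aryldiazoacetate in one step.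

Step 9
Reactants: 13 ethyl 2-{5-bromo-3-methoxy-2-[(Ar-methyl)oxy]phenyl}-2-diazoacetate
Product: 14 ethyl (2S,3R)-5-bromo-7-methoxy-2-Ar-2,3-dihydro-1-benzofuran-3-carboxylate (2,3-cis)
Conditions: Rh2(R-PTTL)4 [dirhodium tetrakis(N-phthaloyl-(R)-tert-leucinate)] (1 mol%), toluene, −60 °C
Reagents that add atoms: none
Why: Enantioselective intramolecular 1,5 C–H insertion of the aryl/ester rhodium carbenoid into the benzylic ether C–H bond, catalysed by the chiral divalent-rhodium carboxylate, closes the dihydrofuran ring through the C2–C3 bond; the concerted insertion gives the 2,3-cis ester kinetically because the aryl group turns away from the catalyst wall, and the tert-leucinate ligands select the carbenoid face that sets C2 (S) and C3 (R).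

Step 10
Reactants: 14 ethyl (2S,3R)-5-bromo-7-methoxy-2-Ar-2,3-dihydro-1-benzofuran-3-carboxylate
Product: 15 [(2S,3S)-5-bromo-7-methoxy-2-Ar-2,3-dihydro-1-benzofuran-3-yl]methanol (2,3-cis)
Conditions: iBu2AlH (2.5 equiv), CH2Cl2, −78 °C; aq. potassium sodium tartrate
Reagents that add atoms: none
Why: Ester-to-alcohol reduction with the Lewis-acidic, non-basic hydride iBu2AlH at low temperature, so that the epimerisable C3 (cis to the 2-aryl group) is never enolised.

Step 11
Reactants: 15 [(2S,3S)-5-bromo-7-methoxy-2-Ar-2,3-dihydro-1-benzofuran-3-yl]methanol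
Product: 16 (2S,3S)-5-bromo-7-methoxy-2-Ar-3-[(triisopropylsilyloxy)methyl]-2,3-dihydro-1-benzofuran (DHB–Br)
Conditions: TIPSOTf, 2,6-lutidine, CH2Cl2, 0 °C
Reagents that add atoms: triisopropylsilyl trifluoromethanesulfonate, CC(C)[Si](OS(=O)(=O)C(F)(F)F)(C(C)C)C(C)C
Why: Silylation of the primary alcohol with a silyl triflate and a hindered base, giving a bulky triisopropylsilyl ether that tolerates the organolithium, the lithium amide and BF3·OEt2 used later.

Step 12
Reactants: 16 DHB–Br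
Product: 18 DHB–CH2OH (the 5-hydroxymethyl compound), via DHB-5-carbaldehyde 17 (not isolated)
Conditions: n-BuLi, THF, −78 °C; DMF, −78 °C; then MeOH, NaBH4, −78 → 0 °C
Reagents that add atoms: N,N-dimethylformamide, CN(C)C=O
Why: Bromine–lithium exchange on the aryl bromide, Bouveault-type formylation of the aryllithium with DMF and in-flask borohydride reduction of the aldehyde released on adding methanol turn C5–Br into C5–CH2OH without a basic aqueous step.

Step 13
Reactants: 18 DHB–CH2OH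
Product: 19 DHB–CH2Br (the 5-bromomethyl compound)
Conditions: CBr4, PPh3, 2,6-lutidine, CH2Cl2, 0 °C; used crude
Reagents that add atoms: tetrabromomethane, BrC(Br)(Br)Br
Why: Appel bromination of the primary benzylic alcohol under neutral conditions, the product being used at once because a 4-alkoxy-3-methoxybenzyl bromide ionises easily.

**Union, lactone, diazo compound, key step, endgame**

Step 14
Reactants: 8 (1S,2S)-1-Ar-2-(prop-2-en-1-yl)propane-1,3-diol; 19 DHB–CH2Br
Product: 20 (1S,2S)-1-Ar-2-{[(DHB-methyl)oxy]methyl}pent-4-en-1-ol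
Conditions: Ag2O, 4 Å molecular sieves, CH2Cl2, rt, dark (8 in 1.5-fold excess)
Reagents that add atoms: none
Why: Silver-oxide-mediated Williamson-type etherification, in which silver assists departure of bromide from the activated benzylic carbon and the less hindered primary hydroxyl of the 1,3-diol is alkylated in preference to the secondary benzylic one, with no strong base that could cleave or shift the aryl silyl ethers.

Step 15
Reactants: 20 (1S,2S)-1-Ar-2-{[(DHB-methyl)oxy]methyl}pent-4-en-1-ol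
Product: 23 (4S,5S)-5-Ar-4-{[(DHB-methyl)oxy]methyl}oxolan-2-ol (lactol; both anomers), via pentane-1,4,5-triol 21 (not isolated), via hydroxy aldehyde 22 (not isolated)
Conditions: K2OsO4·2H2O (2 mol%), NaIO4, 2,6-lutidine, dioxane/H2O 3:1, rt
Reagents that add atoms: sodium periodate, [Na+].[O-]I(=O)(=O)=O
Why: Lemieux–Johnson cleavage, in which osmium-catalysed dihydroxylation of the only alkene and periodate scission give the aldehyde that the C7 hydroxyl traps as the five-membered lactol, while the buffered, ozone-free medium leaves the electron-rich arenes and benzylic ethers alone.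

Step 16
Reactants: 23 (4S,5S)-5-Ar-4-{[(DHB-methyl)oxy]methyl}oxolan-2-ol
Product: 24 (4S,5S)-5-Ar-4-{[(DHB-methyl)oxy]methyl}oxolan-2-one (cis-4,5-disubstituted γ-lactone)
Conditions: Pr4N[RuO4] (5 mol%), N-methylmorpholine N-oxide, 4 Å molecular sieves, CH2Cl2, rt
Reagents that add atoms: none
Why: Ley–Griffith oxidation of the lactol to the γ-lactone with catalytic perruthenate and the amine oxide as terminal oxidant under neutral anhydrous conditions, under which C7 and C8 cannot enolise and stay cis.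

Step 17
Reactants: 24 (4S,5S)-5-Ar-4-{[(DHB-methyl)oxy]methyl}oxolan-2-one
Product: 26 (4S,5S)-5-Ar-3-diazo-4-{[(DHB-methyl)oxy]methyl}oxolan-2-one, via 3-trifluoroacetyl lactone 25 (not isolated)
Conditions: LiN(SiMe3)2, THF, −78 °C; CF3CO2CH2CF3, −78 °C; then MeSO2N3, Et3N, H2O (1 equiv), MeCN, rt
Reagents that add atoms: methanesulfonyl azide, CS(=O)(=O)N=[N+]=[N-]
Why: Detrifluoroacetylative Regitz-type diazo transfer, in which the lactone enolate is C-acylated by the trifluoroethyl ester to activate C8' and the sulfonyl azide then delivers N2 with loss of the trifluoroacetyl group as the N-acyl sulfonamide, a detour needed because a plain lactone is not acidic enough for direct transfer.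

Step 18
Reactants: 26 (4S,5S)-5-Ar-3-diazo-4-{[(DHB-methyl)oxy]methyl}oxolan-2-one
Product: 27 endo,endo-2-Ar-6-DHB-3,7-dioxabicyclo[3.3.0]octan-4-one (furofuranone; C2 = C7; C4 = C9'; C5 = C8'; C6 = C7'; C1 = C8; 7S,8S,7'S,8'R)
Conditions: Rh2(OAc)4 (2 mol%), CH2Cl2, rt, slow addition of 26
Reagents that add atoms: none
Why: Rh2(OAc)4 expels N2 from 26 to give an electrophilic divalent-rhodium carbenoid at C8', which inserts through a concerted, hydride-transfer-like three-centre transition state into the C7'–H bond, forming C8'–C7' and releasing the catalyst. The closest known reaction type is the dirhodium-carboxylate-catalysed 1,5 C–H insertion of α-diazo-γ-butyrolactones into benzylic ether C–H bonds, which gives endo-aryl furofuranones. The one ring closed is the second tetrahydrofuran (C8'–C8–C9–O–C7'), a five-membered ring formed by 1,5-insertion. C8' is fixed by the lactone, because two five-membered rings can only be cis-fused, so the C8 configuration from the aldol dictates it. C7' is set in the insertion transition state, where the C–H bond aligns with the carbenoid carbon while the aryl group points away from the dirhodium core, which puts it cis to the lactone carbonyl (endo); together with the cis lactone from the anti-aldol this places both aryl groups on the concave face. The step needs site selectivity for C7'–H over 1,2-hydride shift from C8–H and over remote C–H bonds, and this is secured by the double activation of C7'–H by oxygen and aryl, the strain-free five-membered geometry and the poor alignment of C8–H in the rigid lactone.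

Step 19
Reactants: 27 endo,endo-2-Ar-6-DHB-3,7-dioxabicyclo[3.3.0]octan-4-one
Product: 28 endo,endo-2-Ar-6-DHB-3,7-dioxabicyclo[3.3.0]octan-4-ol (lactol; both anomers)
Conditions: iBu2AlH (1.2 equiv), CH2Cl2, −78 °C
Reagents that add atoms: none
Why: Partial reduction of the γ-lactone by a single hydride from iBu2AlH at −78 °C, where the tetrahedral aluminium hemiacetal is stable, should give the lactol without epimerising any centre.

Step 20
Reactants: 28 endo,endo-2-Ar-6-DHB-3,7-dioxabicyclo[3.3.0]octan-4-ol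
Product: 29 endo,endo-2-Ar-6-DHB-3,7-dioxabicyclo[3.3.0]octane (tris-silyl ether of the target; 7S,8S,7'S,8'S)
Conditions: Et3SiH, BF3·OEt2, CH2Cl2, −78 °C
Reagents that add atoms: none
Why: Ionic hydrogenation of the lactol, in which BF3·OEt2 ionises the hemiacetal to the non-benzylic C9' oxocarbenium ion and Et3SiH delivers hydride to it, while at −78 °C the benzylic ethers at C7, C7' and C2 of the dihydrobenzofuran stay un-ionised so that the endo,endo and cis arrangements are kept.

Step 21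
Reactants: 29 endo,endo-2-Ar-6-DHB-3,7-dioxabicyclo[3.3.0]octane
Product: 30 endo,endo-2-(4-hydroxy-3-methoxyphenyl)-6-[(2S,3S)-2-(4-hydroxy-3-methoxyphenyl)-3-(hydroxymethyl)-7-methoxy-2,3-dihydro-1-benzofuran-5-yl]-3,7-dioxabicyclo[3.3.0]octane (7S,8S,7'S,8'S; the target)
Conditions: Bu4NF, AcOH (1:1), THF, 0 °C → rt
Reagents that add atoms: none
Why: Fluoride-induced cleavage of the two aryl tert-butyldimethylsilyl ethers and the primary triisopropylsilyl ether, with acetic acid buffering the phenoxides so that no quinone methide forms and no benzylic ether carbon epimerises.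

**Compound list**

1 | pent-4-enoic acid | C=CCCC(=O)O | starting material
2 | (S)-4-benzyl-1,3-oxazolidin-2-one | O=C1N[C@@H](Cc2ccccc2)CO1 | starting material
3 | (S)-4-benzyl-3-(pent-4-enoyl)-1,3-oxazolidin-2-one | C=CCCC(=O)N1[C@@H](Cc2ccccc2)COC1=O | intermediate
4 | vanillin | COc1cc(C=O)ccc1O | starting material
5 | 4-(tert-butyldimethylsilyloxy)-3-methoxybenzaldehyde | COc1cc(C=O)ccc1O[Si](C)(C)C(C)(C)C | intermediate
6 | (4S)-4-benzyl-3-[(2R,3S)-3-Ar-2-(prop-2-en-1-yl)-3-(trimethylsilyloxy)propanoyl]-1,3-oxazolidin-2-one | C=CC[C@@H](C(=O)N1[C@@H](Cc2ccccc2)COC1=O)[C@H](O[Si](C)(C)C)c1ccc(O[Si](C)(C)C(C)(C)C)c(OC)c1 | intermediate (not isolated)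
7 | (4S)-4-benzyl-3-[(2R,3S)-3-Ar-3-hydroxy-2-(prop-2-en-1-yl)propanoyl]-1,3-oxazolidin-2-one | C=CC[C@@H](C(=O)N1[C@@H](Cc2ccccc2)COC1=O)[C@H](O)c1ccc(O[Si](C)(C)C(C)(C)C)c(OC)c1 | intermediate
8 | (1S,2S)-1-Ar-2-(prop-2-en-1-yl)propane-1,3-diol | C=CC[C@@H](CO)[C@H](O)c1ccc(O[Si](C)(C)C(C)(C)C)c(OC)c1 | intermediate
9 | 4-bromo-2-methoxyphenol | COc1cc(Br)ccc1O | starting material
10 | 4-bromo-2-iodo-6-methoxyphenol | COc1cc(Br)cc(I)c1O | intermediate
11 | [4-(tert-butyldimethylsilyloxy)-3-methoxyphenyl]methanol | COc1cc(CO)ccc1O[Si](C)(C)C(C)(C)C | intermediate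
12 | 5-bromo-1-iodo-3-methoxy-2-[(Ar-methyl)oxy]benzene | COc1cc(Br)cc(I)c1OCc1ccc(O[Si](C)(C)C(C)(C)C)c(OC)c1 | intermediate
13 | ethyl 2-{5-bromo-3-methoxy-2-[(Ar-methyl)oxy]phenyl}-2-diazoacetate | CCOC(=O)C(=[N+]=[N-])c1cc(Br)cc(OC)c1OCc1ccc(O[Si](C)(C)C(C)(C)C)c(OC)c1 | intermediate
14 | ethyl (2S,3R)-5-bromo-7-methoxy-2-Ar-2,3-dihydro-1-benzofuran-3-carboxylate (cis) | Brc1cc(OC)c2c(c1)[C@@H](C(=O)OCC)[C@@H](c1ccc(O[Si](C)(C)C(C)(C)C)c(OC)c1)O2 | intermediate
15 | [(2S,3S)-5-bromo-7-methoxy-2-Ar-2,3-dihydro-1-benzofuran-3-yl]methanol (cis) | Brc1cc(OC)c2c(c1)[C@@H](CO)[C@@H](c1ccc(O[Si](C)(C)C(C)(C)C)c(OC)c1)O2 | intermediate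
16 | DHB–Br, (2S,3S)-5-bromo-7-methoxy-2-Ar-3-[(triisopropylsilyloxy)methyl]-2,3-dihydro-1-benzofuran | Brc1cc(OC)c2c(c1)[C@@H](CO[Si](C(C)C)(C(C)C)C(C)C)[C@@H](c1ccc(O[Si](C)(C)C(C)(C)C)c(OC)c1)O2 | intermediate
17 | DHB-5-carbaldehyde | O=Cc1cc(OC)c2c(c1)[C@@H](CO[Si](C(C)C)(C(C)C)C(C)C)[C@@H](c1ccc(O[Si](C)(C)C(C)(C)C)c(OC)c1)O2 | intermediate (not isolated)
18 | DHB–CH2OH | OCc1cc(OC)c2c(c1)[C@@H](CO[Si](C(C)C)(C(C)C)C(C)C)[C@@H](c1ccc(O[Si](C)(C)C(C)(C)C)c(OC)c1)O2 | intermediate
19 | DHB–CH2Br | BrCc1cc(OC)c2c(c1)[C@@H](CO[Si](C(C)C)(C(C)C)C(C)C)[C@@H](c1ccc(O[Si](C)(C)C(C)(C)C)c(OC)c1)O2 | intermediate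
20 | (1S,2S)-1-Ar-2-{[(DHB-methyl)oxy]methyl}pent-4-en-1-ol | C=CC[C@@H](COCc1cc(OC)c2c(c1)[C@@H](CO[Si](C(C)C)(C(C)C)C(C)C)[C@@H](c1ccc(O[Si](C)(C)C(C)(C)C)c(OC)c1)O2)[C@H](O)c1ccc(O[Si](C)(C)C(C)(C)C)c(OC)c1 | intermediate
21 | (1S,2S)-1-Ar-2-{[(DHB-methyl)oxy]methyl}pentane-1,4,5-triol (C4 epimers) | OCC(O)C[C@@H](COCc1cc(OC)c2c(c1)[C@@H](CO[Si](C(C)C)(C(C)C)C(C)C)[C@@H](c1ccc(O[Si](C)(C)C(C)(C)C)c(OC)c1)O2)[C@H](O)c1ccc(O[Si](C)(C)C(C)(C)C)c(OC)c1 | intermediate (not isolated)
22 | (3S,4S)-4-Ar-4-hydroxy-3-{[(DHB-methyl)oxy]methyl}butanal | O=CC[C@@H](COCc1cc(OC)c2c(c1)[C@@H](CO[Si](C(C)C)(C(C)C)C(C)C)[C@@H](c1ccc(O[Si](C)(C)C(C)(C)C)c(OC)c1)O2)[C@H](O)c1ccc(O[Si](C)(C)C(C)(C)C)c(OC)c1 | intermediate (not isolated)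
23 | (4S,5S)-5-Ar-4-{[(DHB-methyl)oxy]methyl}oxolan-2-ol (anomers) | COc1cc([C@H]2OC(O)C[C@H]2COCc2cc(OC)c3c(c2)[C@@H](CO[Si](C(C)C)(C(C)C)C(C)C)[C@@H](c2ccc(O[Si](C)(C)C(C)(C)C)c(OC)c2)O3)ccc1O[Si](C)(C)C(C)(C)C | intermediate
24 | (4S,5S)-5-Ar-4-{[(DHB-methyl)oxy]methyl}oxolan-2-one | COc1cc([C@H]2OC(=O)C[C@H]2COCc2cc(OC)c3c(c2)[C@@H](CO[Si](C(C)C)(C(C)C)C(C)C)[C@@H](c2ccc(O[Si](C)(C)C(C)(C)C)c(OC)c2)O3)ccc1O[Si](C)(C)C(C)(C)C | intermediate
25 | (4S,5S)-5-Ar-4-{[(DHB-methyl)oxy]methyl}-3-(trifluoroacetyl)oxolan-2-one (C3 epimers/enol) | COc1cc([C@H]2OC(=O)C(C(=O)C(F)(F)F)[C@H]2COCc2cc(OC)c3c(c2)[C@@H](CO[Si](C(C)C)(C(C)C)C(C)C)[C@@H](c2ccc(O[Si](C)(C)C(C)(C)C)c(OC)c2)O3)ccc1O[Si](C)(C)C(C)(C)C | intermediate (not isolated)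
26 | (4S,5S)-5-Ar-3-diazo-4-{[(DHB-methyl)oxy]methyl}oxolan-2-one | COc1cc([C@H]2OC(=O)C(=[N+]=[N-])[C@H]2COCc2cc(OC)c3c(c2)[C@@H](CO[Si](C(C)C)(C(C)C)C(C)C)[C@@H](c2ccc(O[Si](C)(C)C(C)(C)C)c(OC)c2)O3)ccc1O[Si](C)(C)C(C)(C)C | intermediate (key-step precursor)
27 | endo,endo-2-Ar-6-DHB-3,7-dioxabicyclo[3.3.0]octan-4-one (7S,8S,7'S,8'R) | COc1cc([C@H]2OC(=O)[C@@H]3[C@H]2CO[C@@H]3c2cc(OC)c3c(c2)[C@@H](CO[Si](C(C)C)(C(C)C)C(C)C)[C@@H](c2ccc(O[Si](C)(C)C(C)(C)C)c(OC)c2)O3)ccc1O[Si](C)(C)C(C)(C)C | intermediate (key-step product)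
28 | endo,endo-2-Ar-6-DHB-3,7-dioxabicyclo[3.3.0]octan-4-ol (anomers) | COc1cc([C@H]2OC(O)[C@@H]3[C@H]2CO[C@@H]3c2cc(OC)c3c(c2)[C@@H](CO[Si](C(C)C)(C(C)C)C(C)C)[C@@H](c2ccc(O[Si](C)(C)C(C)(C)C)c(OC)c2)O3)ccc1O[Si](C)(C)C(C)(C)C | intermediate
29 | endo,endo-2-Ar-6-DHB-3,7-dioxabicyclo[3.3.0]octane (7S,8S,7'S,8'S) | COc1cc([C@H]2OC[C@@H]3[C@H]2CO[C@@H]3c2cc(OC)c3c(c2)[C@@H](CO[Si](C(C)C)(C(C)C)C(C)C)[C@@H](c2ccc(O[Si](C)(C)C(C)(C)C)c(OC)c2)O3)ccc1O[Si](C)(C)C(C)(C)C | intermediate
30 | CNP0303197.1, endo,endo-furofuran with (2S,3S)-cis-dihydrobenzofuran (7S,8S,7'S,8'S) | COc1cc([C@H]2OC[C@@H]3[C@H]2CO[C@@H]3c2cc(OC)c3c(c2)[C@@H](CO)[C@@H](c2ccc(O)c(OC)c2)O3)ccc1O | target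

**Step count and risks**

Total steps: 21. Longest linear sequence: 17 steps (vanillin 4 → 5 → 11 → 12 → 13 → 14 → 15 → 16 → 18 → 19 → 20 → 23 → 24 → 26 → 27 → 28 → 29 → 30; steps 2, 6 and 7–21).

Steps most likely to fail:

Step 9. The chiral catalyst may discriminate the two carbenoid faces poorly on this 2,6-disubstituted aryl benzyl ether carrying an ethyl ester, and the kinetic cis ester may partly epimerise at C3. The fallback replaces catalyst control by a classical resolution. It sets out from 13, which is cyclised with achiral Rh2(OAc)4 in CH2Cl2 to the racemic cis ester, that is 14 together with its mirror image ethyl (2R,3S)-5-bromo-7-methoxy-2-Ar-2,3-dihydro-1-benzofuran-3-carboxylate F1. Reduction with iBu2AlH at −78 °C gives 15 together with the enantiomeric alcohol [(2R,3R)-5-bromo-7-methoxy-2-Ar-2,3-dihydro-1-benzofuran-3-yl]methanol F2. Esterification of the pair with (S)-O-methylmandelic acid (DCC, DMAP cat., CH2Cl2, 0 °C) gives two diastereomers, the (2S,3S)-alcohol (S)-O-methylmandelate F3 and the (2R,3R)-alcohol (S)-O-methylmandelate F4. These are separated by chromatography or crystallisation, and F3 is cleaved with iBu2AlH at −78 °C, which brings the route back at 15.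

Step 20. BF3·OEt2 may ionise the electron-rich benzylic C7–O or C7'–O bond (or C2–O of the dihydrobenzofuran), and reclosure would move an aryl group to the exo (or trans) position. The fallback avoids any cationic step. It sets out from 27, whose lactone is opened with LiBH4 (THF, 0 °C → rt) to the 1,4-diol with a free C7 benzylic hydroxyl and a C9' primary hydroxyl F5. TsCl, pyridine and DMAP (cat.) at 0 °C → rt sulfonylate the primary hydroxyl selectively to the primary C9' tosylate F6, which is not isolated because the C7 hydroxyl displaces it in a 5-exo-tet SN2 reaction at the primary carbon. No benzylic C–O bond is broken, and the route is rejoined at 29, with 28 bypassed.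

Step 14. The secondary benzylic hydroxyl may compete for the bromide (regioisomeric and double ethers), and the labile bromide may be lost by solvolysis on silver. The fallback blocks the competing hydroxyl before the diol stage. It sets out from 7, which is silylated with Et3SiOTf and 2,6-lutidine to the O-triethylsilyl aldol adduct F7. LiBH4 then removes the auxiliary to give the mono-protected primary alcohol (2S,3S)-3-Ar-2-(prop-2-en-1-yl)-3-(triethylsilyloxy)propan-1-ol F8. Etherification with 19 under Ag2O (or AgOTf with 2,6-di-tert-butyl-4-methylpyridine) gives the C7-O-triethylsilyl ether of the coupled product F9. Pyridinium p-toluenesulfonate in MeOH at 0 °C removes only the secondary triethylsilyl group, and the route is rejoined at 20.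

**Further compounds**

F1 | step 9 | ethyl (2R,3S)-5-bromo-7-methoxy-2-Ar-2,3-dihydro-1-benzofuran-3-carboxylate (enantiomer of 14) | Brc1cc(OC)c2c(c1)[C@H](C(=O)OCC)[C@H](c1ccc(O[Si](C)(C)C(C)(C)C)c(OC)c1)O2
F2 | step 9 | [(2R,3R)-5-bromo-7-methoxy-2-Ar-2,3-dihydro-1-benzofuran-3-yl]methanol (enantiomer of 15) | Brc1cc(OC)c2c(c1)[C@H](CO)[C@H](c1ccc(O[Si](C)(C)C(C)(C)C)c(OC)c1)O2
F3 | step 9 | [(2S,3S)-5-bromo-7-methoxy-2-Ar-2,3-dihydro-1-benzofuran-3-yl]methyl (S)-2-methoxy-2-phenylacetate | Brc1cc(OC)c2c(c1)[C@@H](COC(=O)[C@@H](OC)c1ccccc1)[C@@H](c1ccc(O[Si](C)(C)C(C)(C)C)c(OC)c1)O2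
F4 | step 9 | [(2R,3R)-5-bromo-7-methoxy-2-Ar-2,3-dihydro-1-benzofuran-3-yl]methyl (S)-2-methoxy-2-phenylacetate | Brc1cc(OC)c2c(c1)[C@H](COC(=O)[C@@H](OC)c1ccccc1)[C@H](c1ccc(O[Si](C)(C)C(C)(C)C)c(OC)c1)O2
F5 | step 20 | (S)-Ar-[(3S,4S,5S)-5-DHB-4-(hydroxymethyl)oxolan-3-yl]methanol (1,4-diol from 27) | COc1cc([C@@H](O)[C@@H]2CO[C@H](c3cc(OC)c4c(c3)[C@@H](CO[Si](C(C)C)(C(C)C)C(C)C)[C@@H](c3ccc(O[Si](C)(C)C(C)(C)C)c(OC)c3)O4)[C@@H]2CO)ccc1O[Si](C)(C)C(C)(C)C
F6 | step 20 | primary C9' p-toluenesulfonate of F5 | COc1cc([C@@H](O)[C@@H]2CO[C@H](c3cc(OC)c4c(c3)[C@@H](CO[Si](C(C)C)(C(C)C)C(C)C)[C@@H](c3ccc(O[Si](C)(C)C(C)(C)C)c(OC)c3)O4)[C@@H]2COS(=O)(=O)c2ccc(C)cc2)ccc1O[Si](C)(C)C(C)(C)C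
F7 | step 14 | (4S)-4-benzyl-3-[(2R,3S)-3-Ar-2-(prop-2-en-1-yl)-3-(triethylsilyloxy)propanoyl]-1,3-oxazolidin-2-one | C=CC[C@@H](C(=O)N1[C@@H](Cc2ccccc2)COC1=O)[C@H](O[Si](CC)(CC)CC)c1ccc(O[Si](C)(C)C(C)(C)C)c(OC)c1
F8 | step 14 | (2S,3S)-3-Ar-2-(prop-2-en-1-yl)-3-(triethylsilyloxy)propan-1-ol | C=CC[C@@H](CO)[C@H](O[Si](CC)(CC)CC)c1ccc(O[Si](C)(C)C(C)(C)C)c(OC)c1
F9 | step 14 | C7-O-triethylsilyl ether of 20 | C=CC[C@@H](COCc1cc(OC)c2c(c1)[C@@H](CO[Si](C(C)C)(C(C)C)C(C)C)[C@@H](c1ccc(O[Si](C)(C)C(C)(C)C)c(OC)c1)O2)[C@H](O[Si](CC)(CC)CC)c1ccc(O[Si](C)(C)C(C)(C)C)c(OC)c1
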